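The target is made and lost in the same flask, so its worth at the end of a run depends on how long it has stood there. The share asked for is a selectivity: target over target plus over-reaction product plus side product. The runs never read the side product, so I take it as small.

| flask | starting material | partner | temperature | remark | time |
|---|---|---|---|---|---|
| south-east | 48 mM | 100 mM | −5 °C | run made earlier |  |
| south | 48 mM | 160 mM | 25 °C | run made earlier |  |
| north-west | 72 mM | 72 mM | −5 °C | run made earlier |  |
| dawn | 48 mM | 72.0 mM | 50 °C |  | 4.0 h |
| midnight | 48 mM | 72.0 mM |  | at 0 °C until 80 min, from then on at 50 °C | 4.0 h |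
| autumn | 48 mM | 72.0 mM | 25 °C |  | 4.0 h |
| summer | 48 mM | 72.0 mM | 0 °C |  | 4.0 h |

- south-east (time / h: target / %, over-reaction product / %): 6.00: 1, 3; 10.0: 0, 0; 15.0: 3, 0; 30.0: 5, 0; 50.0: 2, 0; 72.0: 0, 0
- south (time / h: target / %, over-reaction product / %): 1.33: 0, 0; 2.50: 2, 0; 3.00: 2, 0; 6.00: 11, 7; 10.0: 10, 10; 15.0: 17, 17
- north-west (time / h: target / %, over-reaction product / %): 6.00: 0, 3; 20.0: 1, 0; 30.0: 0, 1; 50.0: 5, 2; 72.0: 0, 0

(each reading ± 2 percentage points)

- percent here means starting material units held: one side product counts as two

1. which flask leads in share of target in all that became target or over-reaction product or side product ("all alike" within 1.5 percentage points) (dawn / midnight / autumn / summer / all alike)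
2. share of target in all that became target or over-reaction product or side product, dawn
3. share of target in all that became target or over-reaction product or side product, midnight
4. share of target in all that became target or over-reaction product or side product, autumn
5. share of target in all that became target or over-reaction product or side product, summer

The south run at 25 °C gives the loss of target in two ways. By slope, over-reaction product rises 10 percentage points between 6.00 h and 15.0 h while target stands near 14.0 % of the charge, which gives 0.0794 /h. By ratio, a steady feed of target makes over-reaction product over target about half of n = kt, the number of target lives, while n is small, and 17 % over 17 % at 15.0 h gives 0.133 /h.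

The ratio value is higher than the slope value, so I test both in the full form for a steady feed, s = (1 − e^−n)/n. At 15.0 h the slope value gives 58.4 %, the ratio value 43.3 %, and the reading is 50.0 %. The ratio cheats by its shortcut, since n is 2.00 there and no longer small. The slope rests on a difference of two readings, each with a scatter of 2 points. I take the midpoint in logarithms, 0.103 /h, which returns 50.9 %. This is the target loss constant, the fraction of standing target lost per hour at the south run's temperature.

For temperature I work in powers of ten. The south-east run reads 5 % target at 30.0 h, and the south run, with more partner, reads 2 % at 3.00 h and 11 % at 6.00 h. Taking 3.00 h as its time for that level gives a rough factor of 10.0 between the two runs. Partner and temperature both differ there (−5 °C against 25 °C), but I assume the whole factor belongs to temperature and holds for the loss of target too, and I spread its logarithm evenly over the degrees. The lives come to 2.80 for dawn, 1.87 for midnight counting its hot hours, 0.411 for autumn and 0.0604 for summer. My shares are 33.5 %, 45.3 %, 82.0 % and 97.0 %.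

The forecast names summer as leader and gives 50 % for dawn, 58 % for midnight, 72 % for autumn and 78 % for summer, on the ground that “The share of target therefore falls with conversion”. We name the same leader, but my dawn share is lower than its number and my autumn share higher.

The simulation gives summer as leader, with 7.07 % for dawn, 15.6 % for midnight, 81.7 % for autumn and 99.2 % for summer.

    starting material → intermediate (k = 2.30 × 10⁻⁵ /s, Ea = 88.0 kJ/mol)
    partner + intermediate → target (k = 3.07 × 10⁻⁴ /M/s, Ea = 75.0 kJ/mol)
    2 partner → homo product (k = 7.94 × 10⁻⁵ /M/s, Ea = 58.0 kJ/mol)
    partner ⇌ dormant form (K = 0.370, k = 2.52 × 10⁻⁵ /s, Ea = 97.0 kJ/mol, ΔH = −30.0 kJ/mol)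
    target → over-reaction product (k = 3.53 × 10⁻⁵ /s, Ea = 87.0 kJ/mol)
    starting material + target → side product (k = 6.21 × 10⁻⁵ /M/s, Ea = 77.0 kJ/mol)
    (constants at 25 °C)

My reckoning lands close in autumn, 82.0 % against 81.7 %, and stands well off at dawn, 33.5 % against 7.07 %. Dawn has not come to rest at 4.00 h: it still holds 33.2 % intermediate. At 40.0 h that is down to 4.34 %, over-reaction product has gone from 60.5 % to 94.5 %, and the share has fallen to 0.0534 %. Summer at 40.0 h still holds 87.9 % starting material, and its share is 91.6 %, where the lives give 75.1 %.

A flask like dawn kept at 35 °C has 0.886 lives, so the rule gives 66.3 %. The computed share is 54.8 %.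

The data are calculated with made-up constants; the scatter is artificial.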